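- How far has the starting complex reacted in the flask with 30 mM of it and 0.800 equiv of incoming ligand at 10 h, and how much of the unused ligand is still free?

| flask | starting complex | incoming ligand | remark | time |
|---|---|---|---|---|
| red | 42 mM | 0.80 equiv | run made earlier |  |
| ochre | 66 mM | 0.80 equiv | run made earlier |  |
| amber | 30 mM | 1.2 equiv | run made earlier |  |
| flask | 30 mM | 0.800 equiv |  | 10 h |

| run | time / h | starting complex / % | complex with two exchanged / % |
|---|---|---|---|
| red | 1.50 | 82.5 | 1.3 |
| red | 3.00 | 80.4 | 1.6 |
| red | 5.00 | 79.6 | 3.3 |
| red | 6.00 | 79.7 | 2.4 |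
| red | 8.00 | 80.0 | 3.2 |
| red | 10.0 | 80.6 | 2.6 |
| ochre | 0.667 | 85.2 | 1.3 |
| ochre | 2.00 | 80.3 | 2.1 |
| ochre | 4.00 | 79.6 | 2.2 |
| ochre | 5.00 | 80.2 | 2.5 |
| ochre | 8.00 | 80.7 | 2.3 |
| ochre | 10.0 | 82.1 | 3.9 |
| amber | 0.833 | 83.7 | 1.5 |
| amber | 1.50 | 80.2 | 1.0 |
| amber | 3.00 | 76.9 | 2.9 |
| amber | 5.00 | 76.5 | 2.8 |
| amber | 10.0 | 76.6 | 3.8 |

(readings scatter by 0.5 percentage points)

* part of the starting complex that has reacted at 10 h
* share of the unused incoming ligand that is free and not bound as idle adduct, at 10 h

- the analysis behind the earlier runs scatters by 0.5 percentage points, standard deviation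
- the earlier runs do not show how much of incoming ligand is bound; that part of a forecast is a guess

- The curve of the flask starts from amber, which has the same concentration of starting complex and loses 16.3% of it by 0.833 h; assuming that the early rate goes with the ligand charge, I scale this to an average slope of 0.130 h⁻¹.

- For the level I follow one molecule of incoming ligand and ask its chance of sitting on the complex at the asked time: the landing share, which is the reacted part plus the two-exchanged reading, which carries a second ligand, divided by the equivalents charged.

- At 10 h the landing share reads 27.5% in red at 42 mM and 27.3% in ochre at 66 mM, about the same, but amber at 30 mM and 1.2 equiv reads less, 22.7%, so I carry over the mean of red and ochre, 27.4%, and assume that it holds for the flask at 30 mM.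

- Taking off the mean two-exchanged reading of red and ochre, I expect the flask to level near 18.6% reacted, and by my estimate the slope meets that level at a knee near 1.43 h; for the free share I have only a guess.

- The forecast says 20% reacted and 90% free, with ligand loss of “perhaps 10% at 30 mM”, and its reacted part stands above my level.

- The flask gives 19.9% reacted and 14.3% free, the forecast's free share being 76 percentage points too high, and at 10.0 h c(idle adduct) is 4.45 mM while the incoming ligand, the limiting reagent, keeps 3.1% of its charge unbound against 80% of the starting complex.

    leaving ligand + incoming ligand ⇌ idle adduct, settled at all times (K = 2500 M⁻¹)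
    complex with two exchanged + incoming ligand ⇌ leaving ligand + complex with three exchanged (K = 2.60, k = 4.30 M⁻¹ h⁻¹)
    2 incoming ligand → homo dimer (k = 35.0 M⁻¹ h⁻¹)
    starting complex + incoming ligand ⇌ leaving ligand + complex with one exchanged (K = 0.610, k = 13.0 M⁻¹ h⁻¹)
    complex with one exchanged + incoming ligand ⇌ leaving ligand + complex with two exchanged (K = 1.20, k = 12.0 M⁻¹ h⁻¹)

- The landing share of the flask comes to 28.2%, and in the neighbour flask with 12 mM of starting complex at the same equivalents it comes to 27.3%.

All runs are calculated for an exercise; scatter was added.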